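## Retrosynthetic overview

1. Target 25 ⇐ tertiary allylic boronic ester 23 by Zweifel vinylation (boron-to-carbon 1,2-shift with retention), which adds the last carbon substituent of the quaternary centre.
2. 23 ⇐ secondary allylic carbamate 20 + homoallylic boronic ester 10 by lithiation–borylation. The stereospecific 1,2-metallate shift of the C12 chain from boron to carbon builds the quaternary stereocentre and is the key step.
3. 20 ⇐ secondary boronic ester 13 + iodoalkene 17 (from (S)-but-3-yn-2-ol 14) by Zweifel-type coupling; 13 ⇐ 11 by one-carbon homologation with lithiated ethyl carbamate (two more 1,2-shifts).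
4. 11 ⇐ 10 by a new cobalt-hydride cycloisomerisation. The only ring, the methylidenecyclohexane, is formed here on the portion of 10 meant for the left arm, before the halves are joined; the rest of 10 stays acyclic.
5. 10 ⇐ enyne 5 (zirconium-catalysed carboalumination, then ethylene oxide) ⇐ bromides 1 + 2 (copper-catalysed asymmetric SN2' alkylation).

Assumption: 1, 2 and 14 are bought as such; the Me3Si cap of 1 is a protecting group (five skeleton atoms); in step 1 the ligand antipode that gives the (S) product is the one meant, its sense being assigned by analogy. Cb = N,N-diisopropylcarbamoyl, pin = pinacolato.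

## Route

Step 1
Reactants: 1 4-bromo-1-(trimethylsilyl)but-1-yne; 2 (E)-1-bromo-2-methylbut-2-ene
Product: 4 trimethyl[(5S)-5,6-dimethylhept-6-en-1-yn-1-yl]silane, via butynylmagnesium bromide 3 (not isolated)
Conditions: 1, Mg, Et2O, 35 °C; added over 1 h to 2, Cu(O2CC4H3S) (copper thiophene-2-carboxylate, 3 mol %), (S,S,S)-phosphoramidite [O,O'-(S)-1,1'-binaphthyl-2,2'-diyl N,N-bis((S)-1-(2-methoxyphenyl)ethyl)phosphoramidite, 3.3 mol %], CH2Cl2, −78 °C
Reagents that add atoms: none
Why: Copper-catalysed asymmetric allylic alkylation (SN2'): the alkylcopper adds to the methyl-bearing γ-carbon of the allylic bromide with loss of bromide and the chiral ligand selects the alkene face, setting the CH(CH3)–C(CH3)=CH2 stereocentre as (S).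

Step 2
Reactants: 4 trimethyl[(5S)-5,6-dimethylhept-6-en-1-yn-1-yl]silane
Product: 5 (5S)-5,6-dimethylhept-6-en-1-yne
Conditions: K2CO3 (0.2 equiv), MeOH, 23 °C
Reagents that add atoms: none
Why: Base-catalysed methanolysis of the alkynyl C–Si bond (protodesilylation) frees the terminal alkyne without touching the stereocentre.

Step 3
Reactants: 5 (5S)-5,6-dimethylhept-6-en-1-yne
Product: 7 (3E,7S)-4,7,8-trimethylnona-3,8-dien-1-ol, via alkenyldimethylalane 6 (not isolated)
Conditions: Me3Al (2 equiv), Cp2ZrCl2 (0.25 equiv), CH2Cl2, 0 → 23 °C; volatiles removed; n-BuLi, hexane/THF, −78 → 0 °C; ethylene oxide (3 equiv), 0 → 23 °C; water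
Reagents that add atoms: trimethylaluminium, C[Al](C)C; ethylene oxide, C1CO1
Why: Negishi zirconium-catalysed carboalumination adds CH3 and Al syn across the terminal alkyne with Al on the terminal carbon, which fixes the (E)-trisubstituted alkene, and the derived lithium alanate opens ethylene oxide with retention of that geometry; the hindered 1,1-disubstituted alkene is inert.

Step 4
Reactants: 7 (3E,7S)-4,7,8-trimethylnona-3,8-dien-1-ol
Product: 8 (3S,6E)-9-iodo-2,3,6-trimethylnona-1,6-diene
Conditions: I2, PPh3, imidazole, CH2Cl2, 0 → 23 °C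
Reagents that add atoms: iodine, II
Why: Appel iodination, an SN2 displacement of the alkoxyphosphonium by iodide at the primary carbon; alkenes and the stereocentre are untouched.

Step 5
Reactants: 8 (3S,6E)-9-iodo-2,3,6-trimethylnona-1,6-diene
Product: 10 4,4,5,5-tetramethyl-2-[(3E,7S)-4,7,8-trimethylnona-3,8-dien-1-yl]-1,3,2-dioxaborolane, via homoallyllithium reagent 9 (not isolated)
Conditions: t-BuLi (2.1 equiv), Et2O/pentane, −78 °C; 2-isopropoxy-4,4,5,5-tetramethyl-1,3,2-dioxaborolane, −78 → 23 °C; water
Reagents that add atoms: 2-isopropoxy-4,4,5,5-tetramethyl-1,3,2-dioxaborolane, CC(C)OB1OC(C)(C)C(C)(C)O1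
Why: Iodine–lithium exchange followed by electrophilic borylation of the primary alkyllithium gives the pinacol ester; 10 is the branch point, part going to step 6 and part kept for step 11.

Step 6
Reactants: 10 4,4,5,5-tetramethyl-2-[(3E,7S)-4,7,8-trimethylnona-3,8-dien-1-yl]-1,3,2-dioxaborolane
Product: 11 4,4,5,5-tetramethyl-2-{2-[(1R,3S)-2,2,3-trimethyl-6-methylidenecyclohexyl]ethyl}-1,3,2-dioxaborolane
Conditions: Co(salen)Cl (5 mol %; salen = N,N'-bis(3,5-di-tert-butylsalicylidene)-1,2-cyclohexanediaminate), PhSiH3 (10 mol %), benzene (0.02 M), 22 °C, stopped as soon as 10 is consumed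
Reagents that add atoms: none
Why: Proposed new method: a cobalt-hydride hydrogen-atom-transfer cycloisomerisation in which the hydride of trivalent cobalt (from Co(salen)Cl and PhSiH3) delivers H• to the CH2 terminus of the isopropenyl group, the tertiary radical closes 6-endo on the CH carbon of the (E)-trisubstituted alkene through a chair transition state with the ring methyl and the borylethyl chain both equatorial (hence cis, new centre R), and divalent cobalt then takes H• back from the least hindered β-position, the methyl group, to leave the exocyclic methylene and regenerate the hydride; the closest known reaction types are the Co(salen)-catalysed radical isomerisation and 5-exo cycloisomerisation of alkenes and the Cp2TiCl-mediated radical cyclisation of epoxy-polyenes, which ends in exocyclic alkenes from the same kind of tertiary cyclohexyl radical.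

Step 7
Reactants: 11 4,4,5,5-tetramethyl-2-{2-[(1R,3S)-2,2,3-trimethyl-6-methylidenecyclohexyl]ethyl}-1,3,2-dioxaborolane
Product: 13 4,4,5,5-tetramethyl-2-{(2R)-4-[(1R,3S)-2,2,3-trimethyl-6-methylidenecyclohexyl]butan-2-yl}-1,3,2-dioxaborolane, via lithium boronate complex 12 (not isolated)
Conditions: EtOCb (1.3 equiv), s-BuLi (1.3 equiv), (−)-sparteine (1.3 equiv), Et2O, −78 °C, 5 h; 11, −78 °C, 1 h; then reflux, 12 h; water
Reagents that add atoms: ethyl N,N-diisopropylcarbamate, CCOC(=O)N(C(C)C)C(C)C
Why: Lithiation–borylation (Hoppe–Aggarwal homologation): sparteine-controlled deprotonation gives the (S)-lithiated carbamate, which adds to boron with retention, and the 1,2-metallate shift of the primary alkyl group from boron to carbon with inversion (carbamate leaves) sets the methyl-bearing centre as (R).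

Step 8
Reactants: 14 (2S)-but-3-yn-2-ol
Product: 15 (2S)-but-3-yn-2-yl N,N-diisopropylcarbamate
Conditions: iPr2NCOCl (1.2 equiv), Et3N, DMAP (10 mol %), CH2Cl2, reflux
Reagents that add atoms: N,N-diisopropylcarbamoyl chloride, CC(C)N(C(C)C)C(Cl)=O
Why: Carbamoylation (acyl substitution at the carbamoyl chloride) of the secondary alcohol; the C–O stereocentre is not involved.

Step 9
Reactants: 15 (2S)-but-3-yn-2-yl N,N-diisopropylcarbamate
Product: 17 (2S,3E)-4-iodobut-3-en-2-yl N,N-diisopropylcarbamate, via alkenylzirconocene chloride 16 (not isolated)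
Conditions: Cp2Zr(H)Cl (1.2 equiv), THF, 23 °C; I2, 0 °C
Reagents that add atoms: iodine, II
Why: Schwartz hydrozirconation adds Zr–H syn with zirconium at the terminal carbon and iodinolysis of the C–Zr bond proceeds with retention, giving the (E)-iodoalkene.

Step 10
Reactants: 13 4,4,5,5-tetramethyl-2-{(2R)-4-[(1R,3S)-2,2,3-trimethyl-6-methylidenecyclohexyl]butan-2-yl}-1,3,2-dioxaborolane; 17 (2S,3E)-4-iodobut-3-en-2-yl N,N-diisopropylcarbamate
Product: 20 (2S,3E,5R)-5-methyl-7-[(1R,3S)-2,2,3-trimethyl-6-methylidenecyclohexyl]hept-3-en-2-yl N,N-diisopropylcarbamate, via alkenyllithium reagent 18 (not isolated), via lithium alkenylboronate complex 19 (not isolated)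
Conditions: 17 (1.3 equiv), t-BuLi (2.6 equiv), Et2O, −78 °C; 13 in THF, −78 °C, 1 h; PhSeCl (1.5 equiv), THF, −78 °C; mCPBA (2 equiv), −78 → −45 °C
Reagents that add atoms: none
Why: Zweifel-type olefination in its selenium syn-elimination form: the alkenyllithium adds to boron, PhSe+ activates the alkenyl group so that the secondary alkyl group makes a 1,2-shift from boron to carbon with retention at the migrating (R) centre, and oxidation to the selenoxide triggers syn B/Se elimination, which keeps the (E) geometry.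

Step 11
Reactants: 20 (2S,3E,5R)-5-methyl-7-[(1R,3S)-2,2,3-trimethyl-6-methylidenecyclohexyl]hept-3-en-2-yl N,N-diisopropylcarbamate; 10 4,4,5,5-tetramethyl-2-[(3E,7S)-4,7,8-trimethylnona-3,8-dien-1-yl]-1,3,2-dioxaborolane
Product: 23 2-[(3R,4E,6S,9E,13S)-3,6,10,13,14-pentamethyl-1-[(1R,3S)-2,2,3-trimethyl-6-methylidenecyclohexyl]pentadeca-4,9,14-trien-6-yl]-4,4,5,5-tetramethyl-1,3,2-dioxaborolane, via lithiated carbamate 21 (not isolated), via lithium boronate complex 22 (not isolated)
Conditions: 20, s-BuLi (1.2 equiv), TMEDA (1.2 equiv), Et2O, −78 °C, 30 min; 10 (1.5 equiv), −78 °C, 1 h; MgBr2·OEt2, −78 → 23 °C, 12 h; water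
Reagents that add atoms: none
Why: Lithiation–borylation of a secondary allylic carbamate, the key step: deprotonation and α-borylation both go with retention (the branched γ-carbon disfavours γ-attack), and the stereospecific 1,2-metallate shift of the homoallylic chain from boron to carbon with inversion (carbamate leaves) builds the quaternary carbon, (S) as drawn, with both long chains in place.

Step 12
Reactants: 23 2-[(3R,4E,6S,9E,13S)-3,6,10,13,14-pentamethyl-1-[(1R,3S)-2,2,3-trimethyl-6-methylidenecyclohexyl]pentadeca-4,9,14-trien-6-yl]-4,4,5,5-tetramethyl-1,3,2-dioxaborolane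
Product: 25 (1R,3S)-1-[(3R,4E,6S,9E,13S)-6-ethenyl-3,6,10,13,14-pentamethylpentadeca-4,9,14-trien-1-yl]-2,2,3-trimethyl-6-methylidenecyclohexane (target CNP0293684.4), via lithium vinylboronate complex 24 (not isolated)
Conditions: bromoethene (4 equiv), t-BuLi (8 equiv), Et2O, −78 °C; 23 in THF, −78 °C, 1 h; I2 in MeOH, −78 °C; NaOMe in MeOH, −78 → 23 °C
Reagents that add atoms: vinyllithium, [Li]C=C (made in the flask from bromoethene, C=CBr)
Why: Zweifel olefination: vinyllithium forms the boronate, iodine activates the vinyl group so that the tertiary allylic carbon migrates from boron to carbon with retention (1,2-shift), and methoxide induces anti elimination of boron and iodide, leaving the vinyl group on the quaternary (S) centre.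

## Compound list

1 | 4-bromo-1-(trimethylsilyl)but-1-yne | C[Si](C)(C)C#CCCBr | starting material
2 | (E)-1-bromo-2-methylbut-2-ene (tiglyl bromide) | C/C=C(\C)CBr | starting material
3 | [4-(trimethylsilyl)but-3-yn-1-yl]magnesium bromide | C[Si](C)(C)C#CCC[Mg]Br | intermediate
4 | trimethyl[(5S)-5,6-dimethylhept-6-en-1-yn-1-yl]silane | C[Si](C)(C)C#CCC[C@H](C)C(=C)C | intermediate
5 | (5S)-5,6-dimethylhept-6-en-1-yne | C#CCC[C@H](C)C(=C)C | intermediate
6 | dimethyl[(1E,5S)-2,5,6-trimethylhepta-1,6-dien-1-yl]alane | C[Al](C)/C=C(\C)CC[C@H](C)C(=C)C | intermediate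
7 | (3E,7S)-4,7,8-trimethylnona-3,8-dien-1-ol | OCC/C=C(\C)CC[C@H](C)C(=C)C | intermediate
8 | (3S,6E)-9-iodo-2,3,6-trimethylnona-1,6-diene | ICC/C=C(\C)CC[C@H](C)C(=C)C | intermediate
9 | [(3E,7S)-4,7,8-trimethylnona-3,8-dien-1-yl]lithium | [Li]CC/C=C(\C)CC[C@H](C)C(=C)C | intermediate
10 | 4,4,5,5-tetramethyl-2-[(3E,7S)-4,7,8-trimethylnona-3,8-dien-1-yl]-1,3,2-dioxaborolane | CC1(C)OB(OC1(C)C)CC/C=C(\C)CC[C@H](C)C(=C)C | intermediate
11 | 4,4,5,5-tetramethyl-2-{2-[(1R,3S)-2,2,3-trimethyl-6-methylidenecyclohexyl]ethyl}-1,3,2-dioxaborolane | CC1(C)OB(OC1(C)C)CC[C@@H]2C(=C)CC[C@H](C)C2(C)C | intermediate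
12 | lithium boronate complex of 11 carrying the (S)-1-(diisopropylcarbamoyloxy)ethyl group on boron | [Li+].C[C@@H](OC(=O)N(C(C)C)C(C)C)[B-]1(CC[C@@H]2C(=C)CC[C@H](C)C2(C)C)OC(C)(C)C(C)(C)O1 | intermediate
13 | 4,4,5,5-tetramethyl-2-{(2R)-4-[(1R,3S)-2,2,3-trimethyl-6-methylidenecyclohexyl]butan-2-yl}-1,3,2-dioxaborolane | CC1(C)OB(OC1(C)C)[C@H](C)CC[C@@H]2C(=C)CC[C@H](C)C2(C)C | intermediate
14 | (2S)-but-3-yn-2-ol | C[C@H](O)C#C | starting material
15 | (2S)-but-3-yn-2-yl N,N-diisopropylcarbamate | C[C@H](OC(=O)N(C(C)C)C(C)C)C#C | intermediate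
16 | chlorobis(cyclopentadienyl)[(1E,3S)-3-(diisopropylcarbamoyloxy)but-1-en-1-yl]zirconium | C[C@H](OC(=O)N(C(C)C)C(C)C)/C=C/[Zr](Cl)(C1C=CC=C1)C1C=CC=C1 | intermediate
17 | (2S,3E)-4-iodobut-3-en-2-yl N,N-diisopropylcarbamate | C[C@H](OC(=O)N(C(C)C)C(C)C)/C=C/I | intermediate
18 | [(1E,3S)-3-(diisopropylcarbamoyloxy)but-1-en-1-yl]lithium | C[C@H](OC(=O)N(C(C)C)C(C)C)/C=C/[Li] | intermediate
19 | lithium boronate complex of 13 carrying the (1E,3S)-alkenyl group of 18 on boron | [Li+].C[C@H](OC(=O)N(C(C)C)C(C)C)/C=C/[B-]1([C@H](C)CC[C@@H]2C(=C)CC[C@H](C)C2(C)C)OC(C)(C)C(C)(C)O1 | intermediate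
20 | (2S,3E,5R)-5-methyl-7-[(1R,3S)-2,2,3-trimethyl-6-methylidenecyclohexyl]hept-3-en-2-yl N,N-diisopropylcarbamate | C[C@@H](/C=C/[C@H](C)CC[C@@H]1C(=C)CC[C@H](C)C1(C)C)OC(=O)N(C(C)C)C(C)C | intermediate
21 | 20 lithiated at C2 (carbamate carbon), configuration retained | C[C@@]([Li])(/C=C/[C@H](C)CC[C@@H]1C(=C)CC[C@H](C)C1(C)C)OC(=O)N(C(C)C)C(C)C | intermediate
22 | lithium boronate complex of 10 carrying the C2 carbon of 20 on boron | [Li+].C[C@](OC(=O)N(C(C)C)C(C)C)(/C=C/[C@H](C)CC[C@@H]1C(=C)CC[C@H](C)C1(C)C)[B-]2(CC/C=C(\C)CC[C@H](C)C(=C)C)OC(C)(C)C(C)(C)O2 | intermediate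
23 | 2-[(3R,4E,6S,9E,13S)-3,6,10,13,14-pentamethyl-1-[(1R,3S)-2,2,3-trimethyl-6-methylidenecyclohexyl]pentadeca-4,9,14-trien-6-yl]-4,4,5,5-tetramethyl-1,3,2-dioxaborolane | CC1(C)OB(OC1(C)C)[C@@](C)(/C=C/[C@H](C)CC[C@@H]2C(=C)CC[C@H](C)C2(C)C)CC/C=C(\C)CC[C@H](C)C(=C)C | intermediate
24 | lithium vinylboronate complex of 23 | [Li+].C=C[B-]1(OC(C)(C)C(C)(C)O1)[C@@](C)(/C=C/[C@H](C)CC[C@@H]2C(=C)CC[C@H](C)C2(C)C)CC/C=C(\C)CC[C@H](C)C(=C)C | intermediate
25 | (1R,3S)-1-[(3R,4E,6S,9E,13S)-6-ethenyl-3,6,10,13,14-pentamethylpentadeca-4,9,14-trien-1-yl]-2,2,3-trimethyl-6-methylidenecyclohexane | C=C[C@@](C)(/C=C/[C@H](C)CC[C@@H]1C(=C)CC[C@H](C)C1(C)C)CC/C=C(\C)CC[C@H](C)C(=C)C | target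

## Step count and risks

Total step count: 12. Longest linear sequence: 10 steps (1, 2, 3, 4, 5, 6, 7, 10, 11, 12); steps 8 and 9 make the side fragment 17.

The three steps most likely to fail:

**Step 6 (the proposed new cycloisomerisation).** Three things can go wrong. The tertiary radical can return H• from the neighbouring CH(CH3), giving the tetrasubstituted alkene and scrambling that stereocentre. The exocyclic product can re-enter the cycle and drift to the endocyclic isomer. The cis/trans ratio in the radical ring closure may be modest. The fallback sets out from 10 and comes back at 11 using only known reactions. Treating 10 with ClSO3H in 2-nitropropane at −78 °C, the classical proton-initiated cation–olefin cyclisation used for irones and ionones, gives mainly the cis endocyclic isomer 4,4,5,5-tetramethyl-2-{2-[(1R,5S)-2,5,6,6-tetramethylcyclohex-2-en-1-yl]ethyl}-1,3,2-dioxaborolane F3. The known contra-thermodynamic positional alkene isomerisation (acridinium photocatalyst, CrCl3 co-catalyst, hindered pyridine base, blue light) then converts F3 into 11. In that reaction the photochemically formed allyl radical is captured by chromium and the allylchromium is protonated at its ring terminus, which places the double bond in the exocyclic position.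

**Step 1.** A β,γ-dimethyl allylic bromide with a primary alkyl Grignard reagent is at the edge of what copper-catalysed asymmetric allylic alkylation has been shown to do, so both the SN2'/SN2 ratio and the enantiomeric excess are uncertain. This centre is carried into both halves of the target. The fallback sets out from 1 (through its Grignard reagent 3) and comes back at 5. Quenching 3 with 2-isopropoxy-4,4,5,5-tetramethyl-1,3,2-dioxaborolane gives 4,4,5,5-tetramethyl-2-[4-(trimethylsilyl)but-3-yn-1-yl]-1,3,2-dioxaborolane F1. Homologation of F1 with ethyl N,N-diisopropylcarbamate, s-BuLi and (+)-sparteine (reagent-controlled 1,2-metallate shift) gives 4,4,5,5-tetramethyl-2-[(2S)-6-(trimethylsilyl)hex-5-yn-2-yl]-1,3,2-dioxaborolane F2. Zweifel olefination of F2 with isopropenyllithium (from 2-bromopropene and t-BuLi), then I2 and NaOMe in MeOH, installs the isopropenyl group with retention, and the methoxide also removes the silyl cap, giving 5.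

**Step 10.** The alkenyllithium carries a carbamate, and the peracid needed for the syn elimination meets an exocyclic alkene, so yield and E/Z purity are at risk. The fallback sets out from 13 and comes back at 20. Zweifel vinylation of 13 (vinyllithium; I2, MeOH; NaOMe) gives (1R,3S)-2,2,3-trimethyl-6-methylidene-1-[(3R)-3-methylpent-4-en-1-yl]cyclohexane F4. Cross-metathesis of F4 with (2S)-but-3-en-2-yl N,N-diisopropylcarbamate F5 (3 equiv; made from (S)-but-3-en-2-ol with iPr2NCOCl and Et3N), using the second-generation Hoveyda–Grubbs catalyst RuCl2(H2IMes)(=CH-C6H4-2-OiPr) in CH2Cl2 at 40 °C, gives 20 as the (E) isomer; the hindered 1,1-disubstituted ring alkene does not take part.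

Further compounds
F1 | step 1 | 4,4,5,5-tetramethyl-2-[4-(trimethylsilyl)but-3-yn-1-yl]-1,3,2-dioxaborolane | C[Si](C)(C)C#CCCB1OC(C)(C)C(C)(C)O1
F2 | step 1 | 4,4,5,5-tetramethyl-2-[(2S)-6-(trimethylsilyl)hex-5-yn-2-yl]-1,3,2-dioxaborolane | C[Si](C)(C)C#CCC[C@H](C)B1OC(C)(C)C(C)(C)O1
F3 | step 6 | 4,4,5,5-tetramethyl-2-{2-[(1R,5S)-2,5,6,6-tetramethylcyclohex-2-en-1-yl]ethyl}-1,3,2-dioxaborolane | CC1(C)OB(OC1(C)C)CC[C@@H]2C(C)=CC[C@H](C)C2(C)C
F4 | step 10 | (1R,3S)-2,2,3-trimethyl-6-methylidene-1-[(3R)-3-methylpent-4-en-1-yl]cyclohexane | C=C[C@H](C)CC[C@@H]1C(=C)CC[C@H](C)C1(C)C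
F5 | step 10 | (2S)-but-3-en-2-yl N,N-diisopropylcarbamate | C[C@H](OC(=O)N(C(C)C)C(C)C)C=C
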